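All runs were computed with made-up constants; the scatter is artificial.

Start from a one-step world: each D begins one chain, L ends up in chains, and the length at the end is cL over cD, 66.7 units. The dawn run shows a flask with more steps than that.

| flask | L | X | D | Q | remark | time |
|---|---|---|---|---|---|---|
| dawn | 0.10 M | 0.010 M | 1.5 mol% | 0.51 mM | run made earlier |  |
| red | 0.10 M | 0.0100 M | 1.5 mol% | 0.34 mM |  | 5.0 d |
| green | 0.10 M | 0.0100 M | 1.5 mol% | 0.34 mM |  | 1.5 d |

dawn run (percent of the L charged)

| time / h | G / % | L / % |
|---|---|---|
| 3.00 | 0.3 | 90.2 |
| 6.00 | 2.1 | 87.7 |
| 10.0 | 4.0 | 86.0 |
| 15.0 | 6.4 | 84.1 |
| 20.0 | 10.6 | 79.4 |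
| 25.0 | 15.0 | 74.9 |

(readings scatter by 0.5 percentage points)

- the average divides the monomer in chains by the number of chains begun, living and dead together
- the numbers in the tables scatter by 0.5 percentage points (one standard deviation)
- the earlier runs do not show the number of chains; that part of a forecast is a guess

- which of the two ends with the longer chains by the average number of monomer units in a chain (chains begun, living or dead) ("neither" if they lie within 10%) (red / green / neither)
- average number of monomer units in a chain (chains begun, living or dead) at the end, red
- average number of monomer units in a chain (chains begun, living or dead) at the end, green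

First ask how much L can enter chains. In the dawn run L + G stands at 90.5% at the first reading, 3.00 h, and cL minus cX, as a share of cL, is 90.0%. So treat X as the limiting reagent of a fast step that removes its own amount of L, leaving 90.0 mM free.

Next ask how much D can begin chains. The readings do not show this, so assume, as my own reckoning, that in red and green Q removes D one to one and just as fast, leaving 1.16 mM of 1.50 mM.

Now define the terminal length, free L over free D, for red and green: 77.6 units. Once those fast steps are over, the length in these flasks is this figure times the share of free L reacted, divided by the share of free D that has begun chains.

Red and green have the same charges, hence the same terminal length, and red runs 3.33 times as long. The dawn run reads G 15.0% at 25.0 h, less than the 90.0% open to it, so expect green, at 1.5 d, to lie well short of the terminal length. Commit to red as the longer, itself below the terminal length.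

The forecast also says red, with 33 for red and 26 for green, but on other grounds: “I read this as Q retarding until it is consumed”.

The flask gives 66.0 for red and 28.5 for green, so red ends longer.

    L + Z → G + Z, rate k1*[Z]*[L] (k = 0.253 L mol⁻¹ min⁻¹)
    D + Q → E (k = 136 L mol⁻¹ min⁻¹)
    X + L → J (k = 1.86 L mol⁻¹ min⁻¹)
    L + D → Z + G (k = 0.0103 L mol⁻¹ min⁻¹)

Left to 50.0 d, red stands at 78.9, with D at 1.28% of its charge, against the terminal length of 77.6. For the flask like green but with 6 mol% D, the terminal length is 15.9; at 1.50 d that flask stands at 18.3, with G 71.5% and 29% of its D still unspent.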